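A direct plan would build ring A first. 2,6-Dimethoxy-1,4-benzoquinone A1 would be acetoxylated and permethylated to pentamethoxybenzene A2, then acylated and mono-demethylated to the methoxyacetyl phenol A3, closed through an enaminone to 3,5,6,7,8-pentamethoxychromone A4, arylated at C2 with 2-bromo-5-methoxyphenol A5 by zincation and Negishi coupling to the 5-O-methyl flavone A6, and demethylated at O5 with BCl3. Its weakest steps would be: the acetoxylation and permethylation, which would only add oxygen and methyl groups, two of them cleaved again later; the C2 zincation and cross-coupling, which would make the convergent bond on the most advanced intermediate with a hindered free bromophenoxide; and the last demethylation, which would have to tell 5-OMe from 3-OMe beside the same carbonyl.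

**Plan of the new route**

The retrosynthesis cuts C4–C4a and O1–C2 of ring C. Without ring C, ring A is 4,5,6-trimethoxybenzene-1,3-diol, which has a mirror plane through C4a and C7: O1 and O5 are its two equivalent hydroxyls and C4a is its only C–H. Rings A and B are present from the start; ring C arises last, in one thermal annulation with a ring-B α-methoxy β-ketoester that supplies C2, C3 and C4 (C4–C4a first, then O1–C2). O5 is never methylated, so nothing is demethylated; ring B is in place before the chromone exists, so no cross-coupling is run on it; ring A needs no permethylation.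

Key step: step 5

Remark: the α-methoxy β-ketoester and the two open-chain intermediates of the annulation each carry one stereocentre and would be racemic; that carbon becomes the sp2 carbon C3 in the key step, and the target has no stereocentre.

**Route**

Step 1
Reactants: 1 1,2,3-trimethoxybenzene
Product: 2 1,5-dibromo-2,3,4-trimethoxybenzene
Conditions: NBS (2.1 eq), MeCN, 0 → 50 °C
Reagents that add atoms: N-bromosuccinimide, O=C1CCC(=O)N1Br
Why: Electrophilic aromatic bromination, in which each bromine should enter ortho to one outer methoxy group and para to the other, while C5 is activated only by the twisted central methoxy group and the two bromines slow a third substitution.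

Step 2
Reactants: 2 1,5-dibromo-2,3,4-trimethoxybenzene
Product: 3 4,5,6-trimethoxybenzene-1,3-diol
Conditions: Pd2(dba)3 (2 mol %), tBuXPhos (8 mol %), KOH (6 eq), 1,4-dioxane/H2O (1:1), 100 °C, Ar; then 2 M HCl
Reagents that add atoms: potassium hydroxide, [K+].[OH-]
Why: Twofold palladium-catalysed hydroxylation of an aryl bromide (C–O cross-coupling with hydroxide), in which the bulky biaryl phosphine should promote C–O reductive elimination from divalent palladium on this electron-rich ring; the oxidation-prone diol is kept under argon.

Step 3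
Reactants: 4 methyl 2-hydroxy-4-methoxybenzoate
Product: 5 methyl 2-(benzyloxy)-4-methoxybenzoate
Conditions: BnBr (1.2 eq), K2CO3 (2 eq), DMF, 60 °C
Reagents that add atoms: benzyl bromide, BrCc1ccccc1
Why: Williamson etherification masks the future 2'-OH as a benzyl ether that should survive base and heat and can be removed at the end by hydrogenolysis without touching a methyl ether.

Step 4
Reactants: 5 methyl 2-(benzyloxy)-4-methoxybenzoate; 6 methyl methoxyacetate
Product: 8 methyl 3-[2-(benzyloxy)-4-methoxyphenyl]-2-methoxy-3-oxopropanoate, via lithium enolate of methyl methoxyacetate 7 (not isolated)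
Conditions: 6 (2.5 eq), LiHMDS (3.5 eq), THF, −78 °C; then 5, −78 °C → rt; 1 M HCl
Reagents that add atoms: none
Why: Crossed Claisen condensation, in which the preformed α-alkoxy ester enolate acylates the non-enolisable benzoate and deprotonation of the β-ketoester by excess base drives the equilibrium; the α-stereocentre forms racemic and is removed in step 5.

Step 5
Reactants: 3 4,5,6-trimethoxybenzene-1,3-diol; 8 methyl 3-[2-(benzyloxy)-4-methoxyphenyl]-2-methoxy-3-oxopropanoate
Product: 12 2-[2-(benzyloxy)-4-methoxyphenyl]-5-hydroxy-3,6,7,8-tetramethoxy-4H-chromen-4-one, via acylketene 9 (not isolated), via resorcinol monoester 10 (not isolated), via C-acyl diketone 11 (not isolated)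
Conditions: 3 (1.0 eq), 8 (1.5 eq), neat melt, Ar, microwave, 230–240 °C, 15 min, MeOH and H2O distilled off
Reagents that add atoms: none
Why: Mentzer-type thermal chromone annulation: at 230–240 °C ketoester 8 should lose methanol through its enol to give acylketene 9, which acylates one of the two equivalent hydroxyls of 3 to give ester 10, and a thermal Fries-type 1,3-acyl shift (or direct C-acylation by the ketene) to the only ring C–H, ortho to both hydroxyls and para to a methoxy group, gives diketone 11 with the new C4–C4a bond. Ring C then closes by 6-exo-trig addition of an ortho hydroxyl to the aryl ketone carbon (O1–C2) and loss of water, which is irreversible because an aromatic, hydrogen-bonded 4-pyranone results. The closest known reaction type is the solvent-free thermal or microwave condensation of phloroglucinol with aroylacetates and 2-substituted β-ketoesters to 5,7-dihydroxyflavones and 3-substituted chromones. No stereocentre is formed, and the racemic α-carbon of 8 becomes C3. The step needs regioselectivity on ring A and chromone-over-coumarin selectivity: the first is secured by the mirror plane of 3 (either hydroxyl gives the same product, the unused one becomes the chelated 5-OH, and with no ring C–H left a second annulation is impossible), the second by the acid-free conditions, the α-methoxy group and the deactivated, ortho-substituted aryl ketone, all of which disfavour Pechmann-type attack of the ring carbon on the ketone.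

Step 6
Reactants: 12 2-[2-(benzyloxy)-4-methoxyphenyl]-5-hydroxy-3,6,7,8-tetramethoxy-4H-chromen-4-one
Product: 13 5,2'-dihydroxy-3,6,7,8,4'-pentamethoxyflavone
Conditions: H2 (1 atm), 10 % Pd/C, EtOAc/MeOH, rt
Reagents that add atoms: none
Why: Hydrogenolysis of the benzyl aryl ether, under which the tetrasubstituted C2=C3 bond of the vinylogous ester and the five methyl ethers should stay intact.

**Compound list**

1 | 1,2,3-trimethoxybenzene | COc1cccc(OC)c1OC | starting material
2 | 1,5-dibromo-2,3,4-trimethoxybenzene | COc1c(Br)cc(Br)c(OC)c1OC | intermediate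
3 | 4,5,6-trimethoxybenzene-1,3-diol | COc1c(O)cc(O)c(OC)c1OC | intermediate
4 | methyl 2-hydroxy-4-methoxybenzoate | COC(=O)c1ccc(OC)cc1O | starting material
5 | methyl 2-(benzyloxy)-4-methoxybenzoate | COC(=O)c1ccc(OC)cc1OCc1ccccc1 | intermediate
6 | methyl methoxyacetate | COCC(=O)OC | starting material
7 | lithium 1,2-dimethoxyethen-1-olate (lithium enolate of 6) | [Li+].[O-]C(OC)=COC | intermediate
8 | methyl 3-[2-(benzyloxy)-4-methoxyphenyl]-2-methoxy-3-oxopropanoate (racemic) | COC(=O)C(OC)C(=O)c1ccc(OC)cc1OCc1ccccc1 | intermediate
9 | 3-[2-(benzyloxy)-4-methoxyphenyl]-2-methoxyprop-1-ene-1,3-dione (acylketene) | O=C=C(OC)C(=O)c1ccc(OC)cc1OCc1ccccc1 | intermediate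
10 | 5-hydroxy-2,3,4-trimethoxyphenyl 3-[2-(benzyloxy)-4-methoxyphenyl]-2-methoxy-3-oxopropanoate (racemic) | COC(C(=O)Oc1cc(O)c(OC)c(OC)c1OC)C(=O)c1ccc(OC)cc1OCc1ccccc1 | intermediate
11 | 1-[2-(benzyloxy)-4-methoxyphenyl]-3-(2,6-dihydroxy-3,4,5-trimethoxyphenyl)-2-methoxypropane-1,3-dione (racemic) | COC(C(=O)c1ccc(OC)cc1OCc1ccccc1)C(=O)c1c(O)c(OC)c(OC)c(OC)c1O | intermediate
12 | 2-[2-(benzyloxy)-4-methoxyphenyl]-5-hydroxy-3,6,7,8-tetramethoxy-4H-chromen-4-one | COc1ccc(-c2oc3c(OC)c(OC)c(OC)c(O)c3c(=O)c2OC)c(OCc2ccccc2)c1 | intermediate
13 | 5,2'-dihydroxy-3,6,7,8,4'-pentamethoxyflavone | COc1ccc(-c2oc3c(OC)c(OC)c(OC)c(O)c3c(=O)c2OC)c(O)c1 | target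

**Count and risks**

Total steps: 6. Longest linear sequence: 4 steps (1, 2, 5, 6 or 3, 4, 5, 6).

Steps most likely to fail:

Step 5. The acyl transfer may stop at O-acylation, the ring carbon may add to the ketone instead (Pechmann-type closure to a coumarin), or the electron-rich diol may degrade at 240 °C. The fallback sets out from 3 and 5 and comes back to the route at 12, closing ring C at O1–C2. Hoesch reaction of 3 with methoxyacetonitrile (ZnCl2, HCl gas, Et2O, 0 °C) would give 1-(2,6-dihydroxy-3,4,5-trimethoxyphenyl)-2-methoxyethan-1-iminium chloride F1, which hot water would hydrolyse to 1-(2,6-dihydroxy-3,4,5-trimethoxyphenyl)-2-methoxyethan-1-one F2; this ketone keeps the mirror plane, so again only one constitution can form. Ester 5 would be saponified (LiOH, THF/H2O) to 2-(benzyloxy)-4-methoxybenzoic acid F3 and dehydrated (DCC, CH2Cl2) to 2-(benzyloxy)-4-methoxybenzoic anhydride F4. Allan–Robinson condensation of F2 with F4 and Et3N at 160–170 °C, then brief KOH/EtOH–H2O hydrolysis of O-aroyl esters, should give 12.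

Step 2. The second C–O coupling may stall on the bromophenoxide, hydrodebromination may compete, or the phenoxide may oxidise in hot base. The fallback sets out from 2 and comes back at 3. Twofold Miyaura borylation of 2 (B2pin2, Pd(dppf)Cl2, KOAc, dioxane, 90 °C) would give 2,2'-(4,5,6-trimethoxy-1,3-phenylene)bis(4,4,5,5-tetramethyl-1,3,2-dioxaborolane) F5, and oxidation with H2O2/aq NaOH in THF at 0 °C should give 3 under cold, brief conditions.

Step 4. Self-condensation of the methoxyacetate enolate may outrun acylation by the deactivated, ortho-substituted benzoate. The fallback sets out from 6 (through enolate 7) and comes back at 8. Benzylation of commercial 2-hydroxy-4-methoxybenzaldehyde (BnBr, K2CO3, DMF) would give 2-(benzyloxy)-4-methoxybenzaldehyde F6. Aldol addition of enolate 7 (THF, −78 °C) would give methyl 3-[2-(benzyloxy)-4-methoxyphenyl]-3-hydroxy-2-methoxypropanoate F7 as a mixture of diastereomers, and Dess–Martin periodinane oxidation (CH2Cl2, rt) should give 8.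

**Further compounds**

F1 | step 5 | 1-(2,6-dihydroxy-3,4,5-trimethoxyphenyl)-2-methoxyethan-1-iminium chloride | COCC(=[NH2+])c1c(O)c(OC)c(OC)c(OC)c1O.[Cl-]
F2 | step 5 | 1-(2,6-dihydroxy-3,4,5-trimethoxyphenyl)-2-methoxyethan-1-one | COCC(=O)c1c(O)c(OC)c(OC)c(OC)c1O
F3 | step 5 | 2-(benzyloxy)-4-methoxybenzoic acid | COc1ccc(C(=O)O)c(OCc2ccccc2)c1
F4 | step 5 | 2-(benzyloxy)-4-methoxybenzoic anhydride | COc1ccc(C(=O)OC(=O)c2ccc(OC)cc2OCc2ccccc2)c(OCc2ccccc2)c1
F5 | step 2 | 2,2'-(4,5,6-trimethoxy-1,3-phenylene)bis(4,4,5,5-tetramethyl-1,3,2-dioxaborolane) | COc1c(B2OC(C)(C)C(C)(C)O2)cc(B2OC(C)(C)C(C)(C)O2)c(OC)c1OC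
F6 | step 4 | 2-(benzyloxy)-4-methoxybenzaldehyde | COc1ccc(C=O)c(OCc2ccccc2)c1
F7 | step 4 | methyl 3-[2-(benzyloxy)-4-methoxyphenyl]-3-hydroxy-2-methoxypropanoate (mixture of diastereomers) | COC(=O)C(OC)C(O)c1ccc(OC)cc1OCc1ccccc1
A1 | direct plan | 2,6-dimethoxy-1,4-benzoquinone | COC1=CC(=O)C=C(OC)C1=O
A2 | direct plan | pentamethoxybenzene | COc1cc(OC)c(OC)c(OC)c1OC
A3 | direct plan | 1-(2-hydroxy-3,4,5,6-tetramethoxyphenyl)-2-methoxyethan-1-one | COCC(=O)c1c(O)c(OC)c(OC)c(OC)c1OC
A4 | direct plan | 3,5,6,7,8-pentamethoxy-4H-chromen-4-one | COc1coc2c(OC)c(OC)c(OC)c(OC)c2c1=O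
A5 | direct plan | 2-bromo-5-methoxyphenol | COc1ccc(Br)c(O)c1
A6 | direct plan | 2-(2-hydroxy-4-methoxyphenyl)-3,5,6,7,8-pentamethoxy-4H-chromen-4-one | COc1ccc(-c2oc3c(OC)c(OC)c(OC)c(OC)c3c(=O)c2OC)c(O)c1
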